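**Plan**

1. Retrosynthesis (trione ring C‑1…C‑6; hydrindane C‑1′…C‑7a′; spiro atom C‑6 = C‑6′): the two prenyl C=C bonds are cut last (double Wittig on a bis‑acetaldehyde stored as a spiro‑cyclopentene on C‑4), then the C‑4′ carbinol C–O bond (Markovnikov hydration of a ring alkene).
2. The bonds C‑6′(spiro)–C‑7′H2 and C‑3a′–C‑7a′ are then cut together (intramolecular Diels–Alder reaction). This leaves a 1‑oxatriene, which is cut at its exocyclic C=C bond into the trione and (R,E)‑8‑oxolinalool (Knoevenagel condensation).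
3. Enabling feature: the spiro carbon is C‑2 of a cyclic 1,3‑dione, so with C‑5′H, C‑4′(CH3) and C‑3a′H it forms an electron‑poor diene C=CH–C(CH3)=CH. The vinyl group C‑7a′=C‑7′ on the C‑1′ carbinol hangs three atoms from the diene end (a 1,3,8‑nonatriene).
4. Forward order: trione ring with spiro‑cyclopentene lock → in one flask Knoevenagel condensation, 2H‑pyran (the easily made formal [3+3] skeleton) and its thermal reorganisation that closes the cyclohexene and the cyclopentane of the hydrindane at once → hydration → cyclopentene cut open and turned into the two prenyl groups.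
5. Stereochemistry: C‑1′ from (R)‑linalool; C‑3a′, C‑7a′ and the spiro centre arise in the cycloaddition under control of that carbinol; C‑4′ by O2 capture of a tertiary radical anti to the axial trione carbonyl.

Key step: step 4

Remark: enolised triketones are drawn as one tautomer, and commercial (R)‑(−)‑linalool of high enantiomeric purity is assumed; the spiro‑cyclopentene is needed because prenyl C=C bonds would not survive the radical hydration of step 5.

**Step 1**
Reactants: 1 2′,4′,6′‑trihydroxyacetophenone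
Product: 3 2‑acetyl‑3,5‑dihydroxy‑4,4‑di(prop‑2‑en‑1‑yl)cyclohexa‑2,5‑dien‑1‑one, via 3′‑allyl‑2′,4′,6′‑trihydroxyacetophenone 2 (not isolated)
Conditions: NaOMe (2.2 equiv), allyl bromide (2.1 equiv), MeOH, 0 °C → rt
Reagents that add atoms: allyl bromide, C=CCBr
Why: Alkylative dearomatisation by double C‑allylation of the phloroglucinol anion should place the second allyl group geminally on the already substituted, most electron‑rich ring carbon and lock the ring as a non‑aromatic enolised trione (the 3,5‑diallyl and O‑allyl isomers are removed by chromatography); no stereocentre is formed.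

**Step 2**
Reactants: 3 2‑acetyl‑3,5‑dihydroxy‑4,4‑di(prop‑2‑en‑1‑yl)cyclohexa‑2,5‑dien‑1‑one
Product: 4 7‑acetyl‑6,10‑dihydroxyspiro[4.5]deca‑2,6,9‑trien‑8‑one
Conditions: second‑generation Grubbs catalyst RuCl2(=CHPh)(PCy3)(H2IMes) (3 mol %), CH2Cl2, 40 °C
Reagents that add atoms: none
Why: Ring‑closing metathesis of a geminal diallyl unit ties both allyl groups into one cis‑disubstituted cyclopentene that keeps the trione non‑aromatic, should be slow towards hydrogen‑atom transfer in step 5 and stores the two CH2CHO arms released in step 6.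

**Step 3**
Reactants: 5 (R)‑(−)‑linalool
Product: 7 (2E,6R)‑6‑hydroxy‑2,6‑dimethylocta‑2,7‑dienal, via (2E,6R)‑2,6‑dimethylocta‑2,7‑diene‑1,6‑diol 6 (not isolated)
Conditions: SeO2 (1.2 equiv), 1,4‑dioxane, 80 °C
Reagents that add atoms: selenium dioxide, O=[Se]=O
Why: Riley allylic oxidation (ene reaction then [2,3]‑sigmatropic shift) should attack the E‑methyl group of the trisubstituted alkene selectively and carry the primary allylic alcohol 6 on to the E‑enal, leaving the tertiary vinyl carbinol stereocentre untouched.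

**Step 4**
Reactants: 4 7‑acetyl‑6,10‑dihydroxyspiro[4.5]deca‑2,6,9‑trien‑8‑one; 7 (2E,6R)‑6‑hydroxy‑2,6‑dimethylocta‑2,7‑dienal
Product: 10 spiro cycloadduct in which 2‑acetyl‑3‑hydroxycyclohex‑2‑ene‑1,5‑dione is spiro at C‑4 to cyclopent‑3‑ene and at C‑6 to C‑6′ of trans‑fused (1′R)‑1′‑hydroxy‑1′,4′‑dimethyl‑2′,3′,3a′,6′,7′,7a′‑hexahydro‑1′H‑indene (1′‑OH cis to C‑7′; C‑1 carbonyl cis to 7a′‑H), via 1‑oxatriene 8 (not isolated), via 2H‑pyran 9 (not isolated)
Conditions: ethylenediammonium diacetate (10 mol %), toluene, 4 Å molecular sieves, 45 °C; then dilution with toluene to 0.005 M, 2,6‑di‑tert‑butyl‑4‑methylphenol (5 mol %), argon, sealed tube, 130 °C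
Reagents that add atoms: none
Why: Proposed new method: Knoevenagel condensation at the only free ring CH of 4 should give the 1‑oxatriene 8, which rests as the 2H‑pyran 9 (oxa‑6π electrocyclisation, the formal [3+3] annulation of cyclic 1,3‑diones with enals) and is released again on heating by retro‑electrocyclisation, after which its 4π unit C(ring)=CH–C(CH3)=CH adds to the tethered, unactivated vinyl group in an irreversible type 1 intramolecular Diels–Alder reaction with inverse electron demand that drains the pyran–oxatriene equilibrium. The closest known reaction types are the domino Knoevenagel/pericyclic sequences of cyclic 1,3‑diones with enals, the thermal intramolecular Diels–Alder reaction of 1,3,8‑nonatrienes and the cycloadditions of the dienone valence tautomers of 2H‑pyrans; what is new is the use of an alkylidene β‑triketone as the carbon diene. The cyclohexene ring closes by concerted suprafacial [4+2] addition across the diene termini (the dione carbon, which becomes the spiro centre, and the former enal β‑carbon), and the cyclopentane closes in the fused mode through the three‑atom tether, the bridged and the hetero‑Diels–Alder modes being out of reach because the tether starts at the far, E‑configured diene terminus. The trans ring fusion should follow from the anti (tether‑exo) transition state, because in the syn arrangement the fully substituted carbinol carbon would sit over the diene methyl group, and the configuration of both ring‑fusion carbons relative to the (R)‑carbinol follows from the tether conformation that places the hydroxyl, not the larger methyl group, beside the reacting vinyl terminus (less allylic strain and a possible hydrogen bond to a carbonyl oxygen of the approaching dione). The spiro centre is set under Curtin–Hammett control between the two geometric isomers of 8, which interconvert by rotation about the strongly polarised exocyclic C=C bond and by reversible conjugate addition of the amine catalyst, the carbonyl flanked by the quaternary spiro‑cyclopentene carbon taking the inside (later equatorial) diene position and the flat acetyl‑enol half the outside (later axial) position under the incoming CH2 terminus. The step needs carbocyclic over heterocyclic periselectivity and must outrun oligomerisation and the sigmatropic hydrogen shifts open to the dienone, which the E‑enal geometry, the lack of allylic hydrogen on the dienophile side, the buffered near‑neutral medium and high dilution are meant to secure.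

**Step 5**
Reactants: 10 spiro cycloadduct (trione spiro to cyclopent‑3‑ene and to the trans‑fused hexahydroindene)
Product: 12 1′,4′‑diol (hydrate of 10 with C‑4′ as C(CH3)(OH) and C‑5′ as CH2; 4′‑OH equatorial and cis to 3a′‑H; cyclopentene intact), via tertiary hydroperoxide 11 (not isolated)
Conditions: Mn(dpm)3 (20 mol %; dpm = 2,2,6,6‑tetramethylheptane‑3,5‑dionate), PhSiH3 (2.5 equiv), O2 (1 atm), i‑PrOH/CH2Cl2, 0 °C → rt; then PPh3 (1.5 equiv)
Reagents that add atoms: dioxygen, O=O
Why: Mukaiyama hydration by metal‑hydride hydrogen‑atom transfer should put H on C‑5′ and give the tertiary C‑4′ radical, which the trisubstituted alkene forms faster than the cis‑disubstituted cyclopentene, and O2 should be captured on the face opposite the axial C‑1 carbonyl that stands 1,3 to the radical centre, so the new hydroxyl is equatorial and cis to 3a′‑H (hydroperoxide 11 is reduced by PPh3).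

**Step 6**
Reactants: 12 1′,4′‑diol with the cyclopentene still in place
Product: 14 dialdehyde (as 12 but with two 2‑oxoethyl groups on C‑4 of the trione ring), via cis‑cyclopentane‑1,2‑diol 13 (not isolated)
Conditions: OsO4 (2 mol %), NaIO4 (4 equiv), 2,6‑lutidine (2 equiv), 1,4‑dioxane/H2O (3:1), rt
Reagents that add atoms: osmium tetroxide, O=[Os](=O)(=O)=O; sodium periodate, [Na+].[O-][I](=O)(=O)=O
Why: Lemieux–Johnson oxidation should dihydroxylate the only remaining isolated C=C bond (the enol double bond is tetrasubstituted and electron‑poor, and the lutidine buffer spares the triketone) and cleave the cis‑diol 13 to the two CH2CHO arms without touching any stereocentre.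

**Step 7**
Reactants: 14 dialdehyde
Product: 16 CNP0266834.1, 2‑acetyl‑3‑hydroxy‑4,4‑bis(3‑methylbut‑2‑en‑1‑yl)cyclohex‑2‑ene‑1,5‑dione spiro at C‑6 to C‑6′ of (1′R)‑1′,4′‑dihydroxy‑1′,4′‑dimethyloctahydro‑1′H‑indene, via monoprenyl aldehyde 15 (not isolated)
Conditions: i‑PrPPh3I (8 equiv), n‑BuLi (7.5 equiv), THF, 0 °C; then 14, −78 °C → rt; aqueous NH4Cl
Reagents that add atoms: isopropyltriphenylphosphonium iodide, CC(C)[P+](c1ccccc1)(c1ccccc1)c1ccccc1.[I-]
Why: Double Wittig olefination with the non‑stabilised isopropylidene ylide should convert both aldehydes into prenyl C=C bonds (excess ylide covers the enol and hydroxyl protons, while the enolate‑protected triketone and the hindered C‑5 ketone should not react), and no stereocentre is formed or touched.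

**Compound list**

1 | 2′,4′,6′‑trihydroxyacetophenone | CC(=O)c1c(O)cc(O)cc1O | starting material
2 | 3′‑allyl‑2′,4′,6′‑trihydroxyacetophenone | CC(=O)c1c(O)cc(O)c(CC=C)c1O | intermediate (not isolated)
3 | 2‑acetyl‑3,5‑dihydroxy‑4,4‑di(prop‑2‑en‑1‑yl)cyclohexa‑2,5‑dien‑1‑one | CC(=O)C1=C(O)C(CC=C)(CC=C)C(O)=CC1=O | intermediate
4 | 7‑acetyl‑6,10‑dihydroxyspiro[4.5]deca‑2,6,9‑trien‑8‑one (trione ring with spiro‑cyclopent‑3‑ene at C‑4) | CC(=O)C1=C(O)C2(CC=CC2)C(O)=CC1=O | intermediate
5 | (R)‑(−)‑linalool, (3R)‑3,7‑dimethylocta‑1,6‑dien‑3‑ol | C=C[C@](C)(O)CCC=C(C)C | starting material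
6 | (2E,6R)‑2,6‑dimethylocta‑2,7‑diene‑1,6‑diol | OC/C(C)=C/CC[C@@](C)(O)C=C | intermediate (not isolated)
7 | (2E,6R)‑6‑hydroxy‑2,6‑dimethylocta‑2,7‑dienal | O=C/C(C)=C/CC[C@@](C)(O)C=C | intermediate
8 | 7‑acetyl‑6‑hydroxy‑9‑[(2E,6R)‑6‑hydroxy‑2,6‑dimethylocta‑2,7‑dien‑1‑ylidene]spiro[4.5]deca‑2,6‑diene‑8,10‑dione (1‑oxatriene, both geometries at the exocyclic C=C) | CC(=O)C1=C(O)C2(CC=CC2)C(=O)C(=C/C(C)=C/CC[C@@](C)(O)C=C)C1=O | intermediate (not isolated)
9 | 8‑acetyl‑7‑hydroxy‑2‑[(3R)‑3‑hydroxy‑3‑methylpent‑4‑en‑1‑yl]‑3‑methylspiro[2H‑chromene‑6,1′‑cyclopent‑3′‑en]‑5‑one (2H‑pyran, drawn closed through the C‑1 oxygen; both epimers at the pyran sp3 carbon) | CC(=O)C1=C(O)C2(CC=CC2)C(=O)C3=C1OC(CC[C@@](C)(O)C=C)C(C)=C3 | intermediate (not isolated)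
10 | spiro cycloadduct: trione spiro at C‑4 to cyclopent‑3‑ene and at C‑6 to C‑6′ of trans‑fused (1′R)‑1′‑hydroxy‑1′,4′‑dimethyl‑2′,3′,3a′,6′,7′,7a′‑hexahydro‑1′H‑indene | CC(=O)C1=C(O)C4(CC=CC4)C(=O)[C@@]2(C[C@H]3[C@@H](CC[C@@]3(C)O)C(C)=C2)C1=O | intermediate
11 | C‑4′ tertiary hydroperoxide corresponding to 12 | CC(=O)C1=C(O)C4(CC=CC4)C(=O)[C@@]2(C[C@H]3[C@@H](CC[C@@]3(C)O)[C@](C)(OO)C2)C1=O | intermediate (not isolated)
12 | hydrated cycloadduct (1′,4′‑diol, cyclopentene intact) | CC(=O)C1=C(O)C4(CC=CC4)C(=O)[C@@]2(C[C@H]3[C@@H](CC[C@@]3(C)O)[C@](C)(O)C2)C1=O | intermediate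
13 | cis‑cyclopentane‑1,2‑diol from 12 (either face) | CC(=O)C1=C(O)C4(CC(O)C(O)C4)C(=O)[C@@]2(C[C@H]3[C@@H](CC[C@@]3(C)O)[C@](C)(O)C2)C1=O | intermediate (not isolated)
14 | dialdehyde with two 2‑oxoethyl groups on C‑4 (may rest as a lactol with the enol OH) | CC(=O)C1=C(O)C(CC=O)(CC=O)C(=O)[C@@]2(C[C@H]3[C@@H](CC[C@@]3(C)O)[C@](C)(O)C2)C1=O | intermediate
15 | monoprenyl mono‑aldehyde (both configurations at C‑4) | CC(=O)C1=C(O)C(CC=O)(CC=C(C)C)C(=O)[C@@]2(C[C@H]3[C@@H](CC[C@@]3(C)O)[C@](C)(O)C2)C1=O | intermediate (not isolated)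
16 | CNP0266834.1 | CC(=O)C1=C(O)C(CC=C(C)C)(CC=C(C)C)C(=O)[C@@]2(C[C@H]3[C@@H](CC[C@@]3(C)O)[C@](C)(O)C2)C1=O | target

**Totals**

Total step count: 7. Longest linear sequence: 6 steps (steps 1, 2, 4, 5, 6, 7).

**Steps most likely to fail**

Step 4. The diene terminus carries two carbonyl substituents, so its s‑cis conformer is strained and the cycloaddition to the unactivated vinyl group may be slower than oligomerisation of the oxatriene or its simple reclosure to the pyran. The tertiary allylic alcohol may ionise under the acidic enol at 130 °C. The two carbonyl arms at the diene terminus may be discriminated poorly, with loss of control at the spiro centre.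
The fallback uses known reactions only, sets out from 7 and comes back at 10. Horner–Wadsworth–Emmons olefination of 7 with triethyl phosphonoacetate (NaH, THF) should give ethyl (2E,4E,8R)‑8‑hydroxy‑4,8‑dimethyldeca‑2,4,9‑trienoate F1, which is silylated (Me3SiCl, imidazole, DMF) to its trimethylsilyl ether F2. Thermal type 1 intramolecular Diels–Alder reaction of this ordinary ester‑substituted 1,3,8‑nonatriene (toluene, 170 °C, sealed tube) should give trans‑fused ethyl 1,4‑dimethyl‑1‑(trimethylsilyloxy)‑2,3,3a,6,7,7a‑hexahydro‑1H‑indene‑6‑carboxylate F3. The acyl partner is made separately. tert‑Butyl acetoacetate is C,C‑diallylated (NaH, allyl bromide, THF) to tert‑butyl 2‑acetyl‑2‑(prop‑2‑en‑1‑yl)pent‑4‑enoate F4. Ring‑closing metathesis (second‑generation Grubbs catalyst RuCl2(=CHPh)(PCy3)(H2IMes), CH2Cl2) gives tert‑butyl 1‑acetylcyclopent‑3‑ene‑1‑carboxylate F5. CF3CO2H in CH2Cl2 at 0 °C frees 1‑acetylcyclopent‑3‑ene‑1‑carboxylic acid F6, and oxalyl chloride with catalytic DMF gives 1‑acetylcyclopent‑3‑ene‑1‑carbonyl chloride F7. The lithium dienolate of F3 (LiN(i‑Pr)2, THF, −78 °C) is C‑acylated at the ester α‑carbon by F7 from the less hindered equatorial side to give the quaternary keto ester F8. Dieckmann condensation of the methyl ketone onto the ester (LiN(SiMe3)2, THF, −78 °C → rt) closes the trione ring to the silylated spiro trione F9, and work‑up with 1 M HCl removes the silyl group to give the de‑acetyl spiro trione F10. O‑Acetylation (AcCl, Et3N, CH2Cl2, 0 °C) gives the enol acetate F11 (either enol oxygen). The O‑to‑C acyl shift (4‑(dimethylamino)pyridine, Et3N, MeCN) then places the acetyl group on the only free trione carbon and gives 10.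

Step 5. Hydrogen‑atom transfer may also reach the cyclopentene, O2 may be captured on the wrong face of the C‑4′ radical, and the acidic β‑triketone may bind the manganese catalyst.
The fallback sets out from 10 and comes back at 14, removing the competing alkene first. OsO4 (2 mol %) with N‑methylmorpholine N‑oxide (acetone/H2O) should dihydroxylate the unhindered cyclopentene of 10 to the cis‑cyclopentane‑1,2‑diol F12, the ring alkene next to the quaternary spiro carbon staying intact. Mukaiyama hydration under the conditions of step 5, with no second alkene present, then gives the C‑4′ hydroperoxide F13, and PPh3 reduces it to the triol that is compound 13 of the route. NaIO4 (THF/H2O) cleaves this diol to the dialdehyde 14.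

Step 7. The enol and the two tertiary hydroxyls quench the ylide, and the resulting polyanion may react slowly or allow aldehyde enolisation and aldol loss.
The fallback sets out from 14 and comes back at 16 with temporary protection. 1‑(Trimethylsilyl)imidazole (CH2Cl2, rt) caps the enol and both tertiary hydroxyls to give the tris(trimethylsilyl) dialdehyde F14. Wittig olefination with 2.5 equiv of the same ylide (from i‑PrPPh3I and n‑BuLi, THF, −78 °C → rt) passes through the silylated monoprenyl aldehyde F15 and gives the tris(trimethylsilyl) ether of the target F16. Dilute HCl in THF/H2O at 0 °C removes the three silyl groups to give 16.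

**Further compounds**

F1 | step 4 | ethyl (2E,4E,8R)‑8‑hydroxy‑4,8‑dimethyldeca‑2,4,9‑trienoate | CCOC(=O)/C=C/C(C)=C/CC[C@@](C)(O)C=C
F2 | step 4 | ethyl (2E,4E,8R)‑4,8‑dimethyl‑8‑(trimethylsilyloxy)deca‑2,4,9‑trienoate | CCOC(=O)/C=C/C(C)=C/CC[C@@](C)(O[Si](C)(C)C)C=C
F3 | step 4 | trans‑fused ethyl 1,4‑dimethyl‑1‑(trimethylsilyloxy)‑2,3,3a,6,7,7a‑hexahydro‑1H‑indene‑6‑carboxylate (both epimers at C‑6) | CCOC(=O)C1C[C@H]2[C@@H](CC[C@@]2(C)O[Si](C)(C)C)C(C)=C1
F4 | step 4 | tert‑butyl 2‑acetyl‑2‑(prop‑2‑en‑1‑yl)pent‑4‑enoate | CC(=O)C(CC=C)(CC=C)C(=O)OC(C)(C)C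
F5 | step 4 | tert‑butyl 1‑acetylcyclopent‑3‑ene‑1‑carboxylate | CC(=O)C1(CC=CC1)C(=O)OC(C)(C)C
F6 | step 4 | 1‑acetylcyclopent‑3‑ene‑1‑carboxylic acid | CC(=O)C1(CC=CC1)C(=O)O
F7 | step 4 | 1‑acetylcyclopent‑3‑ene‑1‑carbonyl chloride | CC(=O)C1(CC=CC1)C(Cl)=O
F8 | step 4 | ethyl 6‑(1‑acetylcyclopent‑3‑ene‑1‑carbonyl)‑1,4‑dimethyl‑1‑(trimethylsilyloxy)‑2,3,3a,6,7,7a‑hexahydro‑1H‑indene‑6‑carboxylate | CC(=O)C4(CC=CC4)C(=O)[C@@]2(C[C@H]3[C@@H](CC[C@@]3(C)O[Si](C)(C)C)C(C)=C2)C(=O)OCC
F9 | step 4 | silylated de‑acetyl spiro trione (cyclohexane‑1,3,5‑trione spiro to cyclopentene and to the 1′‑(trimethylsilyloxy)hexahydroindene) | O=C1CC(=O)C4(CC=CC4)C(=O)[C@@]12C[C@H]3[C@@H](CC[C@@]3(C)O[Si](C)(C)C)C(C)=C2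
F10 | step 4 | de‑acetyl analogue of 10 (cyclohexane‑1,3,5‑trione spiro to cyclopentene and to the hexahydroindene) | O=C1CC(=O)C4(CC=CC4)C(=O)[C@@]12C[C@H]3[C@@H](CC[C@@]3(C)O)C(C)=C2
F11 | step 4 | enol acetate of F10 (drawn on the C‑1 oxygen) | CC(=O)OC1=CC(=O)C4(CC=CC4)C(=O)[C@@]12C[C@H]3[C@@H](CC[C@@]3(C)O)C(C)=C2
F12 | step 5 | cis‑cyclopentane‑1,2‑diol from 10 (ring alkene C‑4′=C‑5′ intact) | CC(=O)C1=C(O)C4(CC(O)C(O)C4)C(=O)[C@@]2(C[C@H]3[C@@H](CC[C@@]3(C)O)C(C)=C2)C1=O
F13 | step 5 | C‑4′ tertiary hydroperoxide from F12 | CC(=O)C1=C(O)C4(CC(O)C(O)C4)C(=O)[C@@]2(C[C@H]3[C@@H](CC[C@@]3(C)O)[C@](C)(OO)C2)C1=O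
F14 | step 7 | tris(trimethylsilyl) derivative of dialdehyde 14 | CC(=O)C1=C(O[Si](C)(C)C)C(CC=O)(CC=O)C(=O)[C@@]2(C[C@H]3[C@@H](CC[C@@]3(C)O[Si](C)(C)C)[C@](C)(O[Si](C)(C)C)C2)C1=O
F15 | step 7 | tris(trimethylsilyl) monoprenyl mono‑aldehyde | CC(=O)C1=C(O[Si](C)(C)C)C(CC=O)(CC=C(C)C)C(=O)[C@@]2(C[C@H]3[C@@H](CC[C@@]3(C)O[Si](C)(C)C)[C@](C)(O[Si](C)(C)C)C2)C1=O
F16 | step 7 | tris(trimethylsilyl) ether of the target | CC(=O)C1=C(O[Si](C)(C)C)C(CC=C(C)C)(CC=C(C)C)C(=O)[C@@]2(C[C@H]3[C@@H](CC[C@@]3(C)O[Si](C)(C)C)[C@](C)(O[Si](C)(C)C)C2)C1=O
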